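The data stem from a simulated flask with made-up constants; scatter was added.

The teal run, a racemate under the same gas and racemization catalyst as the new flask, carries a built-in zero. With mirror-image hands and no exchange, left-handed substrate plus left-handed product stays at half of the charge, and its readings average 49.2%, a gap smaller than the 0.95 percentage points of scatter on that mean. Exchange is therefore unseen there, and this reckoning treats each hand separately.

| setting | teal | flask |
|---|---|---|
| left-handed substrate | 51 mM | 34 mM |
| right-handed substrate | 51 mM | 34 mM |
| gas | 2.4 mM (held) | 2.4 mM (held) |
| racemization catalyst | 1.7 mM | 1.7 mM |
| remark | run made earlier |  |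
| time |  | 10 min |

teal run (percent of the left-handed substrate and right-handed substrate together charged)

| time / s | left-handed product / % | right-handed product / % | left-handed substrate / % |
|---|---|---|---|
| 10.0 | 6 | 0 | 42 |
| 20.0 | 18 | 2 | 31 |
| 30.0 | 22 | 0 | 28 |
| 60.0 | 33 | 3 | 15 |
| 120 | 48 | 6 | 3 |

(standard deviation of a reading: 1.5 percentage points)

- reagent is single-handed; left-handed substrate and right-handed substrate are mirror images of each other, charged as a racemate, each of them at the stated concentration
- at the start none of the gas is in solution
- an excess is the difference of the two amounts in percent of their sum
- an excess is below zero if the other one leads
- the handed part of reagent does not stay in what it makes, so the products of the two hands are mirror images too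

1. left-handed product and right-handed product together, in percent of the left-handed substrate and right-handed substrate charged together, at 10 min
2. excess of left-handed product over right-handed product in the product at 10 min
3. whether the exchange between left-handed substrate and right-handed substrate keeps pace with the reaction: how far the product's excess at 10 min gets from its value without exchange to its value with instant exchange (above 80% keeps pace, below 20% hardly takes part, else lags behind)

In the teal run the left-handed substrate, at 15% after 60.0 s, reads as a first-order fall with a constant of 0.0201 s⁻¹. The right-handed product of the teal run is the weak link: its readings run from 0% to 6% against a scatter of 1.5 points. A line through the origin, pooling its readings, gives 9.69 × 10⁻⁴ s⁻¹, the slow-hand constant, the first-order constant with which the right-handed substrate is consumed. The selectivity factor, the ratio of the two constants, reads 20.7.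

If percentages carry over to the 34 mM flask, hardly any left-handed substrate remains at 10 min, and right-handed product reaches 22.0%. That gives y 72.0% and an excess of 38.8%.

Reforging the weak link, two standard deviations put the slow-hand constant between 5.38 × 10⁻⁴ s⁻¹ and 0.00140 s⁻¹, so the excess spans 27.5% to 56.7%.

The forecast says y 74% (67% to 82%), excess 39% (31% to 50%), and exchange hardly takes part, on this ground: “The right-handed product gives k ≈ 0.001 /s, so selectivity is about 20”. Its excess range ends lower than the span above.

The flask gives y 68.9%, excess 55.4%, above the forecast's range, and exchange hardly takes part, at 10% of the way.

    gas ⇌ reagent, rate k1*(csat - [reagent]) (kL = 3.07 s⁻¹)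
    left-handed substrate + racemization catalyst ⇌ right-handed substrate + racemization catalyst, rate k2*[racemization catalyst]*[left-handed substrate] forward; the back reaction follows from the equilibrium constant (k = 1.71 M⁻¹ s⁻¹)
    reagent + left-handed substrate → left-handed product (k = 8.92 M⁻¹ s⁻¹)
    2 racemization catalyst → spent catalyst (k = 25.1 M⁻¹ s⁻¹)
    reagent + right-handed substrate → right-handed product (k = 0.275 M⁻¹ s⁻¹)

In the flask, half of the left-handed step's turnover is done by 0.640 min, whereas the right-handed step has 12% of its turnover behind it at 1.00 min, and its net turnover reaches 15.4% at the asked time, below the forecast's right-handed product of about 23 percent. The slow-hand constant 9.69 × 10⁻⁴ s⁻¹ would leave 55.9% of the charged right-handed substrate at 10 min, and its span 43.2% to 72.4%; the flask keeps 62%, and the neighbour flask with 0.68 mM of racemization catalyst keeps 63%.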